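If you book G the way you book reactive groups in a step-growth charge, one mole against one mole, this series becomes a matter of counting turnovers: how many times one charge of G can serve the D beside it.

| setting | midnight | autumn | Saturday's | Sunday's | Wednesday's | Tuesday's | Thursday's |
|---|---|---|---|---|---|---|---|
| D | 0.012 M | 0.012 M | 0.012 M | 0.025 M | 0.050 M | 0.10 M | 0.20 M |
| G | 0.0525 M | 0.0525 M | 0.0525 M | 0.0525 M | 0.0525 M | 0.0525 M | 0.0525 M |
| J | 0.0067 M | 0.020 M | 0.0100 M | 0.0100 M | 0.0100 M | 0.0100 M | 0.0100 M |
| remark | run made earlier | run made earlier |  |  |  |  |  |
| time |  |  | 8.0 d | 8.0 d | 8.0 d | 8.0 d | 8.0 d |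
| volume of the second phase over the first |  |  | 1.0 | 1.0 | 1.0 | 1.0 | 1.0 |

| run | time / h | X / % | D / % |
|---|---|---|---|
| midnight | 3.00 | 3 | 95 |
| midnight | 6.00 | 8 | 91 |
| midnight | 10.0 | 14 | 87 |
| midnight | 20.0 | 32 | 66 |
| midnight | 40.0 | 47 | 44 |
| autumn | 3.00 | 3 | 99 |
| autumn | 10.0 | 9 | 89 |
| autumn | 20.0 | 22 | 77 |
| autumn | 30.0 | 29 | 66 |
| autumn | 40.0 | 36 | 59 |

(standard deviation of a reading: 1.5 percentage points)

- charges count per volume of the first phase; a concentration in a rate is the amount of a species over the volume of its own phase; every rate counts per litre of the first phase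
- the earlier runs hold the two phases in the same ratio of volumes as the flask asked about
- a reading or a percentage of X counts all its forms, free or not
- the concentration of X that is asked is that of its free form alone
- "hardly changes" means that all values lie within two and a half points (for a concentration: within two and a half percent of the largest)

1. [X] (only what is free in solution, in the first phase) at the end for Saturday's, Sunday's, Wednesday's, Tuesday's, Thursday's, in this order
2. how that number moves from the first to the last of them (rises all the way / hardly changes / rises, then falls / falls, then rises / falls all the way)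

My ledger for G, reckoned from the earlier runs:

- Opening balance: the new series is charged with 0.0525 M of G, as much as the earlier runs, while its D climbs from 0.012 M to 0.20 M.
- First debit, to J: over 40.0 h the midnight run, with 0.0067 M of J, loses D at about 0.0205 h⁻¹, and the autumn run, with 0.020 M of J, at about 0.0132 h⁻¹; that ratio of 1.55, read with the scatter, stands near the 1.41 you get by taking one G per J from the charge, so I book one G to each J.
- Balance for D: what remains is 0.0425 M, and I call this U, the budget: the G per litre of first phase still open to D after one G per J.
- Turnovers: U over the D charged gives 3.54 for Saturday's, where the budget is larger than the D, but 0.212 for Thursday's, where G becomes the limiting reagent and the books allow 21.2% of its D to react.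
- Open entry: at 40.0 h in the midnight run, 9.00% of the D charged stands in neither column, and the readings count X in every form, so the budget closes the account for D but does not give free X.

The forecast, on 0.0425 M of usable G, gives 0.0111 M, 0.0217 M, 0.0355 M, 0.0422 M and 0.0425 M, and says the number rises all the way; for the last step it writes: “I therefore take free X ≈ total X, which is an assumption.”

The flask gives 0.00153 M, 0.00319 M, 0.00513 M, 0.00485 M and 0.00456 M of free X, so the number rises, then falls.

    X ⇌ L, rate k1*([X] - [L]/K1) per volume of the first phase (partition coefficient = 2.80, kL = 0.0280 h⁻¹)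
    X → E (k = 0.0120 h⁻¹)
    Q ⇌ G, rate k3*([Q] - [G]/K3) per volume of the first phase (partition coefficient = 1.20, kL = 0.200 h⁻¹)
    D + Q → X (k = 1.20 M⁻¹ h⁻¹)
    Q + J → Z (k = 38.0 M⁻¹ h⁻¹)

In Saturday's at 8.00 d, X counts 53.8% of the D charged, and L, counted in that figure, stands at 41.0% of the D charged, so the free X is 0.00153 M. In Tuesday's at 80.0 d, with G at 0% and Q at 0 M, the D consumed is 0.0425 M, close to the budget U of 0.0425 M. In Thursday's at 80.0 d, with G at 0%, 78.7% of the D remains, so the D consumed is 0.0426 M.

The data are simulated on assumed constants; noise was put on by code.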